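The numbers in the tables are simulated for substances that don't exist; scatter was added.

The climb time of the red flask is the span in which the straight stretch of its target curve, from 15.0 min to 40.0 min, gains the equivalent of the whole charge. It reads 11.0 h. The same stretch puts the wait (induction period) of the red flask at 7.11 min, so the climb time is far longer than the wait. Both are readings, with a scatter of 0.5 percentage points on each point.

| flask | starting material | solid reagent | remark | time |
|---|---|---|---|---|
| red | 1.1 M | 1 equiv | the very flask that is asked about, followed so far |  |
| violet | 2.2 M | 1 equiv | run made earlier |  |
| flask | 1.1 M | 1.00 equiv |  | 2.0 h |

| run | time / min | target / % |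
|---|---|---|
| red | 3.00 | 0 |
| red | 6.00 | 0.1 |
| red | 15.0 | 1.2 |
| red | 40.0 | 5.0 |
| violet | 10.0 | 0.8 |
| violet | 20.0 | 1.4 |
| violet | 50.0 | 4.8 |
| violet | 120 | 11.7 |

(readings scatter by 0.5 percentage points)

- solid, in amounts per volume of the solution: solid reagent
- at the start none of the solid reagent is in solution

- west: doubling the solubility of the solid reagent, all else as stated
- north-east: doubling the dissolution coefficient of the solid reagent, all else as stated

- the target standing at 2.0 h, as a percentage of the starting material charged
- the change that raises the amount of target at 2.0 h, in percent of the starting material charged most ("none" if none brings more than 2 percentage points) (west / north-east / none)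
- amount of target at 2.0 h, in percent of the starting material charged, after north-east

None of the solid reagent is in solution at the start, and a wait fits that. While the line lasts, target in the red flask is the time past the wait divided by the climb time, so 2.0 h gives 17.2 %. The violet run reads a climb time of 16.9 h between its last two readings. With twice the starting material and the same equivalents of solid reagent, the violet run reads 1.30 times the molar rate of the red line, and the red line is used as it stands. That line gives no figure for west or north-east.

The forecast gave 16 %, west as the better change and 20 % after north-east, holding that “Doubling solubility doubles the steady dissolved level”.

The flask gives 16.2 %. West adds 12 points and north-east 8.7 points, which brings it to 24.9 %, so the better change is west.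

    starting material + coupling partner → target (k = 5.67 × 10⁻⁴ L mol⁻¹ s⁻¹)
    starting material → side product (k = 2.32 × 10⁻⁴ s⁻¹)
    solid reagent ⇌ coupling partner, rate k3*(cs3 - [coupling partner]) while solid is left; crystals form when [coupling partner] > cs3 (solubility = 0.500 M, k = 1.48 × 10⁻⁴ s⁻¹)

At 2.0 h the flask is not at rest, with 11 % of its starting material left. Read at 30 min, the same flask holds 3.59 % of target, and the line gives 3.47 % for that time. Read at 5.0 h, it holds 20.7 % where the line gives 44.4 %, and starting material is down to 0.12 %. Left on to 20.0 h, the flask gains 4.6 points of target and 6.7 points of side product, its starting material goes to 0 %, and its coupling partner rises from 0.221 M to 0.500 M.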